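**Retrosynthetic overview**

1. Ring C is closed last by Mitsunobu etherification (O1–C2) of a fully deprotected seco-phenol; O2' is by then inside the pyran, so O1 is the only phenolic oxygen that can reach C2.
2. C4–C4a comes from a Negishi coupling of a β-stereogenic alkylzinc iodide with the 3-iodide of mirror-symmetric 2,6-dihydroxy-4-methoxybenzaldehyde (C3 ≡ C5); this fixes 5-OMe, 7-OH and 8-CHO without a regiochemical choice, and the aldehyde never meets a reductant.
3. C3 is set by lipase desymmetrisation of a prochiral 2-aryl-1,3-propanediol, made from the aryl bromide by malonate arylation and reduction.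
4. The pyran on ring B is built first, in one operation, from a 2-bromo-5-(MOM-oxy)phenol and 3-methylbut-2-enal via a temporary 1,3,2-dioxaborinine ring, an ortho-quinone methide and oxa-6π closure. The enabling feature is the O2'–C2'–C3'(H) phenol unit of ring B: C3' is the only free carbon ortho to O2' (C1' is occupied, here by Br as placeholder for C3), it is activated by O2' and O4', and O4' is masked.
5. Order of rings: ring B (bought), pyran ring (step 2), ring A (bought), ring C (step 11).

Key step: step 2

Assumption: the lipase of step 5 is taken to acetylate the pro-S hydroxymethyl group of diol 9, which is the enantiotopic preference the (3R) target requires; this sense is not known for this aryl group and has to be confirmed.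

**Route**

Step 1
Reactants: 1 4-bromoresorcinol
Product: 2 2-bromo-5-(methoxymethoxy)phenol
Conditions: NaH (2.1 equiv), DMF, 0 °C; MOMCl (1.0 equiv), −30 → 0 °C
Reagents that add atoms: chloromethyl methyl ether, COCCl
Why: Williamson-type O-alkylation of the resorcinol dianion, in which the phenoxide para to bromine is the more basic and less hindered one and should be alkylated first, leaving the ortho-bromo hydroxyl free; no stereocentre is formed.

Step 2
Reactants: 2 2-bromo-5-(methoxymethoxy)phenol; 3 3-methylbut-2-enal
Product: 6 8-bromo-5-(methoxymethoxy)-2,2-dimethyl-2H-chromene, via benzodioxaborinine 4 (not isolated), via ortho-quinone methide 5 (not isolated)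
Conditions: PhB(OH)2 (1.1 equiv), EtCO2H (0.3 equiv), toluene, reflux, azeotropic removal of water
Reagents that add atoms: none
Why: Phenylboronic acid esterifies the free phenol of 2 and binds the aldehyde of 3, so the C–C bond is delivered within the boron ester to the only unsubstituted ortho carbon (between OH and OMOM) and the temporary ring 4 results; at reflux 4 loses the phenylboron oxide unit by cycloreversion to give ortho-quinone methide 5, whose 1-oxatriene closes to form the O–C(CH3)2 bond. The closest known reaction type is the phenylboronic acid-mediated condensation of phenols with α,β-unsaturated aldehydes to 2H-chromenes (ortho-specific hydroxyalkylation followed by electrocyclisation). The pyran ring closes by thermal disrotatory oxa-6π electrocyclisation, driven by rearomatisation of ring B, and no stereocentre is created. The step needs attack at one ortho carbon and closure on one oxygen: the other ortho position carries bromine, the para position is out of reach of the boron template, and the second oxygen is blocked as its MOM ether, so only one chromene can form. Catalytic propionic acid with water removal should leave the MOM acetal and the aryl bromide untouched.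

Step 3
Reactants: 6 8-bromo-5-(methoxymethoxy)-2,2-dimethyl-2H-chromene; 7 diethyl malonate
Product: 8 diethyl 2-[5-(methoxymethoxy)-2,2-dimethyl-2H-chromen-8-yl]propanedioate
Conditions: Pd(dba)2 (2 mol %), P(t-Bu)3·HBF4 (4 mol %), K3PO4, toluene, 70 °C
Reagents that add atoms: none
Why: Palladium-catalysed α-arylation of a malonate enolate, a coupling that accepts electron-rich ortho-alkoxy aryl bromides; the bulky monophosphine favours reductive elimination over Heck-type reaction at the chromene alkene.

Step 4
Reactants: 8 diethyl 2-[5-(methoxymethoxy)-2,2-dimethyl-2H-chromen-8-yl]propanedioate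
Product: 9 2-[5-(methoxymethoxy)-2,2-dimethyl-2H-chromen-8-yl]propane-1,3-diol
Conditions: LiAlH4, THF, 0 °C → rt; H2O quench
Reagents that add atoms: none
Why: Hydride reduction of both esters gives the prochiral 1,3-diol; the MOM acetal, the aryl ether and the chromene alkene are inert to LiAlH4.

Step 5
Reactants: 9 2-[5-(methoxymethoxy)-2,2-dimethyl-2H-chromen-8-yl]propane-1,3-diol
Product: 10 (2S)-3-hydroxy-2-[5-(methoxymethoxy)-2,2-dimethyl-2H-chromen-8-yl]propyl acetate
Conditions: lipase from Burkholderia cepacia (lipase PS), vinyl acetate, t-BuOMe, 25 °C, stopped at the monoacetate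
Reagents that add atoms: vinyl acetate, CC(=O)OC=C
Why: Enzymatic desymmetrisation by irreversible transesterification: the lipase distinguishes the two enantiotopic hydroxymethyl groups and acetylates one, which sets the future C3 (S in 10), while the released vinyl alcohol tautomerises to acetaldehyde and prevents the reverse reaction.

Step 6
Reactants: 10 (2S)-3-hydroxy-2-[5-(methoxymethoxy)-2,2-dimethyl-2H-chromen-8-yl]propyl acetate
Product: 11 (2R)-3-iodo-2-[5-(methoxymethoxy)-2,2-dimethyl-2H-chromen-8-yl]propyl acetate
Conditions: PPh3, I2, imidazole, CH2Cl2, 0 °C, dark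
Reagents that add atoms: iodine, II
Why: Appel-type iodination of the primary alcohol by SN2 at a carbon that is not the stereocentre, so the configuration is untouched (S becomes R only through the priority change); cold, non-basic conditions should suppress 1,3-acetyl migration.

Step 7
Reactants: 12 2,6-dihydroxy-4-methoxybenzaldehyde
Product: 13 2,6-dihydroxy-3-iodo-4-methoxybenzaldehyde
Conditions: N-iodosuccinimide (1.0 equiv), DMF, −10 → 0 °C
Reagents that add atoms: N-iodosuccinimide, O=C1CCC(=O)N1I
Why: Electrophilic aromatic iodination of a phloroglucinol-type ring; C3 and C5 are equivalent through the mirror plane along C1–C4, so mono-iodination can give only one product and the first iodine slows a second substitution.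

Step 8
Reactants: 13 2,6-dihydroxy-3-iodo-4-methoxybenzaldehyde
Product: 14 3-iodo-4-methoxy-2,6-bis(methoxymethoxy)benzaldehyde
Conditions: MOMCl (3 equiv), i-Pr2NEt, CH2Cl2, 0 → 40 °C
Reagents that add atoms: chloromethyl methyl ether, COCCl
Why: Double MOM ether formation (O-alkylation of the two phenols acidified by the ortho aldehyde), so that no acidic proton can quench the organozinc reagent of step 9.

Step 9
Reactants: 11 (2R)-3-iodo-2-[5-(methoxymethoxy)-2,2-dimethyl-2H-chromen-8-yl]propyl acetate; 14 3-iodo-4-methoxy-2,6-bis(methoxymethoxy)benzaldehyde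
Product: 16 (2R)-3-[3-formyl-6-methoxy-2,4-bis(methoxymethoxy)phenyl]-2-[5-(methoxymethoxy)-2,2-dimethyl-2H-chromen-8-yl]propyl acetate, via alkylzinc iodide 15 (not isolated)
Conditions: Zn dust, LiCl, THF, 30 °C; then 14, Pd(OAc)2 (3 mol %), SPhos (6 mol %), THF, 25 → 45 °C
Reagents that add atoms: none
Why: Negishi cross-coupling: LiCl-assisted zinc insertion into the primary C–I bond gives an alkylzinc iodide that tolerates the ester and acetals and does not add to the aryl aldehyde, and Pd/SPhos should couple it with the doubly ortho-substituted aryl iodide faster than β-hydride elimination; the stereocentre is β to the metal and is not touched.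

Step 10
Reactants: 16 (2R)-3-[3-formyl-6-methoxy-2,4-bis(methoxymethoxy)phenyl]-2-[5-(methoxymethoxy)-2,2-dimethyl-2H-chromen-8-yl]propyl acetate
Product: 17 2,6-dihydroxy-3-[(2R)-3-hydroxy-2-(5-hydroxy-2,2-dimethyl-2H-chromen-8-yl)propyl]-4-methoxybenzaldehyde
Conditions: HCl (1.25 M in MeOH), 40 °C
Reagents that add atoms: none
Why: Acid-catalysed acetal exchange and transesterification in methanol remove the three MOM groups and the acetate in one operation; dilute acid at moderate temperature should leave the 2,2-dimethylchromene and the stereocentre intact.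

Step 11
Reactants: 17 2,6-dihydroxy-3-[(2R)-3-hydroxy-2-(5-hydroxy-2,2-dimethyl-2H-chromen-8-yl)propyl]-4-methoxybenzaldehyde
Product: 18 (3R)-7-hydroxy-3-(5-hydroxy-2,2-dimethyl-2H-chromen-8-yl)-5-methoxy-3,4-dihydro-2H-chromene-8-carbaldehyde
Conditions: PPh3, DIAD, THF (0.01 M), 0 °C → rt
Reagents that add atoms: none
Why: Intramolecular Mitsunobu etherification (6-exo-tet): the acidic phenol ortho to the aldehyde is deprotonated by the betaine and only the oxygen next to the side chain can reach the activated primary carbon, the other two phenols being geometrically unable to form a ring; the bond is made at C2, so C3 stays R.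

**Compound list**

1 | 4-bromoresorcinol | Oc1ccc(Br)c(O)c1 | starting material
2 | 2-bromo-5-(methoxymethoxy)phenol | COCOc1ccc(Br)c(O)c1 | intermediate
3 | 3-methylbut-2-enal | CC(C)=CC=O | starting material
4 | 8-bromo-5-(methoxymethoxy)-4-(2-methylprop-1-en-1-yl)-2-phenyl-4H-1,3,2-benzodioxaborinine | COCOc1ccc(Br)c2OB(c3ccccc3)OC(C=C(C)C)c12 | intermediate
5 | 2-bromo-5-(methoxymethoxy)-6-(3-methylbut-2-en-1-ylidene)cyclohexa-2,4-dien-1-one | COCOC1=CC=C(Br)C(=O)C1=CC=C(C)C | intermediate
6 | 8-bromo-5-(methoxymethoxy)-2,2-dimethyl-2H-chromene | Brc1ccc(OCOC)c2C=CC(C)(C)Oc12 | intermediate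
7 | diethyl malonate | CCOC(=O)CC(=O)OCC | starting material
8 | diethyl 2-[5-(methoxymethoxy)-2,2-dimethyl-2H-chromen-8-yl]propanedioate | CCOC(=O)C(C(=O)OCC)c1ccc(OCOC)c2C=CC(C)(C)Oc12 | intermediate
9 | 2-[5-(methoxymethoxy)-2,2-dimethyl-2H-chromen-8-yl]propane-1,3-diol | OCC(CO)c1ccc(OCOC)c2C=CC(C)(C)Oc12 | intermediate
10 | (2S)-3-hydroxy-2-[5-(methoxymethoxy)-2,2-dimethyl-2H-chromen-8-yl]propyl acetate | OC[C@H](c1ccc(OCOC)c2C=CC(C)(C)Oc12)COC(C)=O | intermediate
11 | (2R)-3-iodo-2-[5-(methoxymethoxy)-2,2-dimethyl-2H-chromen-8-yl]propyl acetate | IC[C@H](c1ccc(OCOC)c2C=CC(C)(C)Oc12)COC(C)=O | intermediate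
12 | 2,6-dihydroxy-4-methoxybenzaldehyde | COc1cc(O)c(C=O)c(O)c1 | starting material
13 | 2,6-dihydroxy-3-iodo-4-methoxybenzaldehyde | COc1cc(O)c(C=O)c(O)c1I | intermediate
14 | 3-iodo-4-methoxy-2,6-bis(methoxymethoxy)benzaldehyde | COc1cc(OCOC)c(C=O)c(OCOC)c1I | intermediate
15 | {(2R)-3-acetoxy-2-[5-(methoxymethoxy)-2,2-dimethyl-2H-chromen-8-yl]propyl}zinc iodide | I[Zn]C[C@H](c1ccc(OCOC)c2C=CC(C)(C)Oc12)COC(C)=O | intermediate
16 | (2R)-3-[3-formyl-6-methoxy-2,4-bis(methoxymethoxy)phenyl]-2-[5-(methoxymethoxy)-2,2-dimethyl-2H-chromen-8-yl]propyl acetate | COc1cc(OCOC)c(C=O)c(OCOC)c1C[C@H](c1ccc(OCOC)c2C=CC(C)(C)Oc12)COC(C)=O | intermediate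
17 | 2,6-dihydroxy-3-[(2R)-3-hydroxy-2-(5-hydroxy-2,2-dimethyl-2H-chromen-8-yl)propyl]-4-methoxybenzaldehyde | COc1cc(O)c(C=O)c(O)c1C[C@H](c1ccc(O)c2C=CC(C)(C)Oc12)CO | intermediate
18 | (3R)-7-hydroxy-3-(5-hydroxy-2,2-dimethyl-2H-chromen-8-yl)-5-methoxy-3,4-dihydro-2H-chromene-8-carbaldehyde | COc1cc(O)c(C=O)c2c1C[C@H](c1ccc(O)c3c1OC(C)(C)C=C3)CO2 | target

Total step count: 11. Longest linear sequence: 9 steps (steps 1–6, then 9–11).

**Steps most likely to fail, with fallbacks**

Step 5. The enzyme may discriminate poorly between the two hydroxymethyl groups next to an ortho-alkoxy aryl group, may acylate the other arm, or 1,3-acetyl migration may erode the enantiomeric purity. The fallback sets the stereocentre with a chiral auxiliary and sets out from 8. Saponification and decarboxylation (KOH, aqueous EtOH, reflux; mild acidification and warming) should give [5-(methoxymethoxy)-2,2-dimethyl-2H-chromen-8-yl]acetic acid F2. N-acylation of (R)-4-benzyl-1,3-oxazolidin-2-one (pivaloyl chloride, Et3N, LiCl, THF) gives (4R)-4-benzyl-3-{[5-(methoxymethoxy)-2,2-dimethyl-2H-chromen-8-yl]acetyl}-1,3-oxazolidin-2-one F3. Evans alkylation (NaN(SiMe3)2, THF, −78 °C; 4-methoxybenzyl chloromethyl ether), with the benzyl group of the auxiliary shielding one enolate face, should give (4R)-4-benzyl-3-{(2S)-3-[(4-methoxybenzyl)oxy]-2-[5-(methoxymethoxy)-2,2-dimethyl-2H-chromen-8-yl]propanoyl}-1,3-oxazolidin-2-one F4. Reductive removal of the auxiliary (LiBH4, THF, H2O) gives (2R)-3-[(4-methoxybenzyl)oxy]-2-[5-(methoxymethoxy)-2,2-dimethyl-2H-chromen-8-yl]propan-1-ol F5, and acetylation (Ac2O, pyridine) gives (2S)-3-[(4-methoxybenzyl)oxy]-2-[5-(methoxymethoxy)-2,2-dimethyl-2H-chromen-8-yl]propyl acetate F6. Oxidative removal of the 4-methoxybenzyl group (DDQ, CH2Cl2, pH 7 buffer, 0 °C) comes back to the route at 10.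

Step 2. C–C bond formation at the ortho carbon flanked by OH and OMOM may be slow, so that acid-induced loss of the MOM acetal or self-condensation of the enal takes over. The fallback separates the two bond formations and sets out from 2. O-alkylation with 3-chloro-3-methylbut-1-yne (DBU, CuCl2 (1 mol %), MeCN, 0 °C) gives 1-bromo-4-(methoxymethoxy)-2-[(2-methylbut-3-yn-2-yl)oxy]benzene F1. Heating (N,N-diethylaniline, 180 °C) should bring about aromatic Claisen rearrangement to the only free ortho carbon, 1,5-hydrogen shift and oxa-6π closure, and comes back to the route at 6.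

Step 9. Transmetallation and reductive elimination at the doubly ortho-flanked arylpalladium may be slow, so that protodezincation or β-hydride elimination compete with coupling. The fallback replaces the zinc reagent made in the flask by an isolable boron partner and sets out from 11. Radical borylation (bis(catecholato)diboron, DMF, blue light; then pinacol, Et3N) should give (2R)-2-[5-(methoxymethoxy)-2,2-dimethyl-2H-chromen-8-yl]-3-(4,4,5,5-tetramethyl-1,3,2-dioxaborolan-2-yl)propyl acetate F7. B-alkyl Suzuki–Miyaura coupling of this boronate with 14 (Pd(OAc)2, RuPhos, K3PO4, toluene/H2O, 80 °C) comes back to the route at 16.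

**Further compounds**

F1 | step 2 | 1-bromo-4-(methoxymethoxy)-2-[(2-methylbut-3-yn-2-yl)oxy]benzene | COCOc1ccc(Br)c(OC(C)(C)C#C)c1
F2 | step 5 | [5-(methoxymethoxy)-2,2-dimethyl-2H-chromen-8-yl]acetic acid | OC(=O)Cc1ccc(OCOC)c2C=CC(C)(C)Oc12
F3 | step 5 | (4R)-4-benzyl-3-{[5-(methoxymethoxy)-2,2-dimethyl-2H-chromen-8-yl]acetyl}-1,3-oxazolidin-2-one | O=C1OC[C@@H](Cc2ccccc2)N1C(=O)Cc1ccc(OCOC)c2C=CC(C)(C)Oc12
F4 | step 5 | (4R)-4-benzyl-3-{(2S)-3-[(4-methoxybenzyl)oxy]-2-[5-(methoxymethoxy)-2,2-dimethyl-2H-chromen-8-yl]propanoyl}-1,3-oxazolidin-2-one | O=C1OC[C@@H](Cc2ccccc2)N1C(=O)[C@@H](c1ccc(OCOC)c2C=CC(C)(C)Oc12)COCc1ccc(OC)cc1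
F5 | step 5 | (2R)-3-[(4-methoxybenzyl)oxy]-2-[5-(methoxymethoxy)-2,2-dimethyl-2H-chromen-8-yl]propan-1-ol | COc1ccc(COC[C@H](c2ccc(OCOC)c3C=CC(C)(C)Oc23)CO)cc1
F6 | step 5 | (2S)-3-[(4-methoxybenzyl)oxy]-2-[5-(methoxymethoxy)-2,2-dimethyl-2H-chromen-8-yl]propyl acetate | COc1ccc(COC[C@H](c2ccc(OCOC)c3C=CC(C)(C)Oc23)COC(C)=O)cc1
F7 | step 9 | (2R)-2-[5-(methoxymethoxy)-2,2-dimethyl-2H-chromen-8-yl]-3-(4,4,5,5-tetramethyl-1,3,2-dioxaborolan-2-yl)propyl acetate | CC1(C)OB(C[C@H](c2ccc(OCOC)c3C=CC(C)(C)Oc23)COC(C)=O)OC1(C)C
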